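**Retrosynthetic overview**
1. Last bond: the C16–O ester, from the core alcohol and 3,4-dimethoxycinnamic acid (bromoveratrole + acrylic acid, Heck); one global BBr3 deprotection at the end.
2. C7 carboxyl: directed ortho-lithiation/Boc2O on the finished tetralin.
3. Tetralin ring (the only ring made; both benzene rings come from catechol): C1–C8a closed last, by ring contraction of a seven-membered cyclic aryl–alkyl borate (1,2-shift of C1 from B to C8a).
4. C1–C11 by lithiation–borylation (1,2-metallate shift) of an arylpentyl TIB ester with a secondary side-chain boronate; C4–C4a by stereoretentive aryl–boronate coupling (1,2-shift) of lithiated veratrole.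
5. Stereocentres: C4 and C11 by Cu-catalysed Markovnikov hydroboration, C15 from (S)-3-bromo-2-methylpropan-1-ol, C1 by (+)-sparteine.

Assumption: configuration as in the SMILES, i.e. ring (5R,8S), side chain (2S,6R); labels used below: tetralin C1 (bears side chain), C4 (bears CH3), C4a/C8a fusion, C5/C6 oxygens, C7 carboxyl, side chain C11(CH3)–C12–C13–C14–C15(CH3)–C16(O); TIB = 2,4,6-triisopropylbenzoyl; both enantiomers of sparteine and of the bisphosphine are taken as available.

Step 1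
Reactants: 1 catechol
Product: 2 1,2-dimethoxybenzene
Conditions: MeI, K2CO3, acetone, reflux
Reagents that add atoms: iodomethane CI
Why: Williamson O-methylation of both phenols; the methyl ethers protect the catechol and later direct ortho-lithiation.

Step 2
Reactants: 3 pent-4-en-1-ol
Product: 4 pent-4-en-1-yl 2,4,6-tri(propan-2-yl)benzoate
Conditions: 2,4,6-triisopropylbenzoic acid, PPh3, DIAD, THF, 0 °C → rt
Reagents that add atoms: 2,4,6-tri(propan-2-yl)benzoic acid CC(C)c1cc(C(C)C)c(C(=O)O)c(C(C)C)c1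
Why: Mitsunobu esterification installs the hindered TIB ester that later activates the O–CH2 group for sparteine-controlled lithiation.

Step 3
Reactants: 4 pent-4-en-1-yl 2,4,6-tri(propan-2-yl)benzoate
Product: 5 (4R)-4-(4,4,5,5-tetramethyl-1,3,2-dioxaborolan-2-yl)pentyl 2,4,6-tri(propan-2-yl)benzoate
Conditions: CuCl (5 mol %), bulky P-chiral bisphosphine (QuinoxP*-class, enantiomer A, chosen to give 4R), B2pin2, KOtBu (20 mol %), MeOH (2 equiv), THF, −20 °C
Reagents that add atoms: bis(pinacolato)diboron CC1(C)OB(OC1(C)C)B1OC(C)(C)C(C)(C)O1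
Why: Cu-catalysed enantioselective Markovnikov hydroboration (borylcupration/protonation) of the terminal alkene puts boron on the internal carbon and sets C4 (R) under ligand control.

Step 4
Reactants: 2 1,2-dimethoxybenzene; 5 (4R)-4-(4,4,5,5-tetramethyl-1,3,2-dioxaborolan-2-yl)pentyl 2,4,6-tri(propan-2-yl)benzoate
Product: 8 (4R)-4-(2,3-dimethoxyphenyl)pentyl 2,4,6-tri(propan-2-yl)benzoate, via aryllithium 6 (not isolated), via lithium borate 7 (not isolated)
Conditions: 2 (1.2 equiv), n-BuLi, TMEDA, Et2O, 0 °C → rt; 5, THF, −78 °C; NBS (1.05 equiv), THF–MeOH, −78 °C → rt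
Reagents that add atoms: none
Why: Directed ortho-metalation gives 6, which adds to boron; in borate 7 NBS attacks the ring ortho/para to boron (sites activated by the unhindered OMe), which triggers a 1,2-shift of the secondary alkyl group from B to the ipso carbon and B/Br elimination (stereoretentive transition-metal-free sp2–sp3 boronate coupling), so C4 stays R.

Step 5
Reactants: 9 (2S)-3-bromo-2-methylpropan-1-ol
Product: 10 [(2S)-3-bromo-2-methylpropoxy](tert-butyl)dimethylsilane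
Conditions: TBSCl, imidazole, CH2Cl2, rt
Reagents that add atoms: tert-butyl(chloro)dimethylsilane CC(C)(C)[Si](C)(C)Cl
Why: Standard silylation of the primary alcohol; the stereocentre (future C15) is untouched.

Step 6
Reactants: 10 [(2S)-3-bromo-2-methylpropoxy](tert-butyl)dimethylsilane; 11 but-3-en-1-ylmagnesium bromide
Product: 12 tert-butyl(dimethyl){[(2R)-2-methylhept-6-en-1-yl]oxy}silane
Conditions: 11 (0.5 M in THF, 1.5 equiv), Li2CuCl4 (3 mol %), THF, −20 °C → rt
Reagents that add atoms: none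
Why: Kochi Cu-catalysed sp3–sp3 Grignard coupling at the primary bromide; the stereocentre is β to the reacting carbon and is kept (descriptor changes to R by priority only).

Step 7
Reactants: 12 tert-butyl(dimethyl){[(2R)-2-methylhept-6-en-1-yl]oxy}silane
Product: 13 tert-butyl(dimethyl){[(2R,6S)-2-methyl-6-(4,4,5,5-tetramethyl-1,3,2-dioxaborolan-2-yl)heptyl]oxy}silane
Conditions: CuCl (5 mol %), bisphosphine enantiomer B (= ent-A, chosen to give 6S), B2pin2, KOtBu (20 mol %), MeOH (2 equiv), THF, −20 °C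
Reagents that add atoms: bis(pinacolato)diboron CC1(C)OB(OC1(C)C)B1OC(C)(C)C(C)(C)O1
Why: Same Cu-catalysed Markovnikov hydroboration as step 3; the remote C15 centre does not interfere, so the ligand alone sets C11 (S at the boron-bearing carbon).

Step 8
Reactants: 8 (4R)-4-(2,3-dimethoxyphenyl)pentyl 2,4,6-tri(propan-2-yl)benzoate; 13 tert-butyl(dimethyl){[(2R,6S)-2-methyl-6-(4,4,5,5-tetramethyl-1,3,2-dioxaborolan-2-yl)heptyl]oxy}silane
Product: 16 tert-butyl({(2R,6S,7S,10R)-10-(2,3-dimethoxyphenyl)-2,6-dimethyl-7-(4,4,5,5-tetramethyl-1,3,2-dioxaborolan-2-yl)undecyl}oxy)dimethylsilane, via α-lithio ester 14 (not isolated), via lithium boronate 15 (not isolated)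
Conditions: 8 (1.2 equiv), s-BuLi, (+)-sparteine, Et2O, −78 °C, 5 h; 13, −78 °C, 1 h; then 35 °C, 16 h
Reagents that add atoms: none
Why: Lithiation–borylation (Hoppe–Aggarwal type): (+)-sparteine-directed removal of the pro-R α-H gives configurationally stable 14, borylation with retention gives 15, and the anti 1,2-metallate shift moves C11 from B to C1 (retention at C11, inversion at C1, TIB carboxylate leaving), forming C1–C11 and setting C1; aryl methyl ethers are not lithiated under these conditions.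

Step 9
Reactants: 16 tert-butyl({(2R,6S,7S,10R)-10-(2,3-dimethoxyphenyl)-2,6-dimethyl-7-(4,4,5,5-tetramethyl-1,3,2-dioxaborolan-2-yl)undecyl}oxy)dimethylsilane
Product: 17 tert-butyl({(2R,6S,7S,10R)-10-(6-bromo-2,3-dimethoxyphenyl)-2,6-dimethyl-7-(4,4,5,5-tetramethyl-1,3,2-dioxaborolan-2-yl)undecyl}oxy)dimethylsilane
Conditions: NBS (1.05 equiv), MeCN, 0 °C
Reagents that add atoms: N-bromosuccinimide O=C1CCC(=O)N1Br
Why: Electrophilic aromatic bromination goes para to the unhindered C6-OMe (the flanked C5-OMe is twisted out of conjugation), i.e. at the future C8a next to the chain; the alkyl C–B bond and all stereocentres are inert to NBS.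

Step 10
Reactants: 17 tert-butyl({(2R,6S,7S,10R)-10-(6-bromo-2,3-dimethoxyphenyl)-2,6-dimethyl-7-(4,4,5,5-tetramethyl-1,3,2-dioxaborolan-2-yl)undecyl}oxy)dimethylsilane
Product: 19 tert-butyl({(2R,6S)-6-[(1S,4R)-5,6-dimethoxy-4-methyl-1,2,3,4-tetrahydronaphthalen-1-yl]-2-methylheptyl}oxy)dimethylsilane, via cyclic lithium borate 18 (not isolated)
Conditions: t-BuLi (2.1 equiv), THF (0.02 M), −100 → −78 °C; then NBS (1.1 equiv), THF–MeOH, −78 °C → rt
Reagents that add atoms: none
Why: Proposed new method: Br–Li exchange at C8a and closure onto the pendant Bpin give the seven-membered cyclic borate 18; NBS attacks the electron-rich ring ortho to boron (C8, para to the C5-OMe; ipso attack at C6 converges), the arenium ion triggers a 1,2-shift of C1 from boron to C8a with retention at C1 that contracts the seven-membered boracycle to the six-membered carbocycle, and loss of bromide and MeOBpin re-aromatises; the closest known reaction is the intermolecular NBS-triggered stereospecific coupling of secondary boronic esters with electron-rich aryllithiums (step 4 type), not yet used intramolecularly to close a ring.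

Step 11
Reactants: 19 tert-butyl({(2R,6S)-6-[(1S,4R)-5,6-dimethoxy-4-methyl-1,2,3,4-tetrahydronaphthalen-1-yl]-2-methylheptyl}oxy)dimethylsilane
Product: 21 tert-butyl (5R,8S)-8-[(2S,6R)-7-{[tert-butyl(dimethyl)silyl]oxy}-6-methylheptan-2-yl]-3,4-dimethoxy-5-methyl-5,6,7,8-tetrahydronaphthalene-2-carboxylate, via C7 aryllithium 20 (not isolated)
Conditions: n-BuLi, TMEDA, Et2O, 0 °C → rt; then added to Boc2O, THF, −78 °C → rt
Reagents that add atoms: di-tert-butyl dicarbonate CC(C)(C)OC(=O)OC(=O)OC(C)(C)C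
Why: Directed ortho-metalation occurs at C7, the only ring C–H next to a methoxy group, and trapping of 20 with Boc2O gives the tert-butyl ester directly; no stereocentre is involved.

Step 12
Reactants: 21 tert-butyl (5R,8S)-8-[(2S,6R)-7-{[tert-butyl(dimethyl)silyl]oxy}-6-methylheptan-2-yl]-3,4-dimethoxy-5-methyl-5,6,7,8-tetrahydronaphthalene-2-carboxylate
Product: 22 tert-butyl (5R,8S)-8-[(2S,6R)-7-hydroxy-6-methylheptan-2-yl]-3,4-dimethoxy-5-methyl-5,6,7,8-tetrahydronaphthalene-2-carboxylate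
Conditions: TBAF, THF, rt
Reagents that add atoms: none
Why: Fluoride desilylation frees the primary alcohol; the tert-butyl ester and methyl ethers are stable.

Step 13
Reactants: 2 1,2-dimethoxybenzene
Product: 23 4-bromo-1,2-dimethoxybenzene
Conditions: NBS, MeCN, rt
Reagents that add atoms: N-bromosuccinimide O=C1CCC(=O)N1Br
Why: Electrophilic aromatic bromination of veratrole is para-selective.

Step 14
Reactants: 23 4-bromo-1,2-dimethoxybenzene; 24 acrylic acid
Product: 25 (2E)-3-(3,4-dimethoxyphenyl)prop-2-enoic acid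
Conditions: Pd(OAc)2 (2 mol %), P(o-tol)3, Et3N, DMF, 100 °C; then H3O+
Reagents that add atoms: none
Why: Mizoroki–Heck arylation of acrylic acid gives the E-cinnamic acid through syn insertion and syn β-hydride elimination.

Step 15
Reactants: 22 tert-butyl (5R,8S)-8-[(2S,6R)-7-hydroxy-6-methylheptan-2-yl]-3,4-dimethoxy-5-methyl-5,6,7,8-tetrahydronaphthalene-2-carboxylate; 25 (2E)-3-(3,4-dimethoxyphenyl)prop-2-enoic acid
Product: 26 tert-butyl (5R,8S)-8-[(2S,6R)-7-{[(2E)-3-(3,4-dimethoxyphenyl)prop-2-enoyl]oxy}-6-methylheptan-2-yl]-3,4-dimethoxy-5-methyl-5,6,7,8-tetrahydronaphthalene-2-carboxylate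
Conditions: EDC·HCl, DMAP (cat.), CH2Cl2, rt
Reagents that add atoms: none
Why: Steglich esterification of the only free hydroxyl; the ring carboxyl is masked as its tert-butyl ester, so no self-condensation is possible.

Step 16
Reactants: 26 tert-butyl (5R,8S)-8-[(2S,6R)-7-{[(2E)-3-(3,4-dimethoxyphenyl)prop-2-enoyl]oxy}-6-methylheptan-2-yl]-3,4-dimethoxy-5-methyl-5,6,7,8-tetrahydronaphthalene-2-carboxylate
Product: 27 (5R,8S)-8-[(2S,6R)-7-{[(2E)-3-(3,4-dihydroxyphenyl)prop-2-enoyl]oxy}-6-methylheptan-2-yl]-3,4-dihydroxy-5-methyl-5,6,7,8-tetrahydronaphthalene-2-carboxylic acid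
Conditions: BBr3 (12 equiv), CH2Cl2, −78 → 0 °C; then H2O, under argon
Reagents that add atoms: none
Why: Lewis-acid ether cleavage with BBr3 removes the four aryl methyl ethers and the tert-butyl ester in one operation, while the primary alkyl cinnamate survives at or below 0 °C; no stereocentre is touched.

**Compound list**
1 | catechol (benzene-1,2-diol) | Oc1ccccc1O | starting material
2 | 1,2-dimethoxybenzene | COc1ccccc1OC | intermediate
3 | pent-4-en-1-ol | C=CCCCO | starting material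
4 | pent-4-en-1-yl 2,4,6-tri(propan-2-yl)benzoate | C=CCCCOC(=O)c1c(C(C)C)cc(C(C)C)cc1C(C)C | intermediate
5 | (4R)-4-(4,4,5,5-tetramethyl-1,3,2-dioxaborolan-2-yl)pentyl 2,4,6-tri(propan-2-yl)benzoate | CC(C)c1cc(C(C)C)c(C(=O)OCCC[C@@H](C)B2OC(C)(C)C(C)(C)O2)c(C(C)C)c1 | intermediate
6 | (2,3-dimethoxyphenyl)lithium | [Li]c1cccc(OC)c1OC | intermediate
7 | lithium borate from 5 and 6 (boron bears pinacolate, the 2,3-dimethoxyphenyl group and the (R)-pentan-2-yl carbon) | [Li+].CC(C)c1cc(C(C)C)c(C(=O)OCCC[C@@H](C)[B-]2(c3cccc(OC)c3OC)OC(C)(C)C(C)(C)O2)c(C(C)C)c1 | intermediate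
8 | (4R)-4-(2,3-dimethoxyphenyl)pentyl 2,4,6-tri(propan-2-yl)benzoate | CC(C)c1cc(C(C)C)c(C(=O)OCCC[C@@H](C)c2cccc(OC)c2OC)c(C(C)C)c1 | intermediate
9 | (2S)-3-bromo-2-methylpropan-1-ol | C[C@H](CBr)CO | starting material
10 | [(2S)-3-bromo-2-methylpropoxy](tert-butyl)dimethylsilane | C[C@H](CBr)CO[Si](C)(C)C(C)(C)C | intermediate
11 | but-3-en-1-ylmagnesium bromide | C=CCC[Mg]Br | starting material
12 | tert-butyl(dimethyl){[(2R)-2-methylhept-6-en-1-yl]oxy}silane | C[C@H](CCCC=C)CO[Si](C)(C)C(C)(C)C | intermediate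
13 | tert-butyl(dimethyl){[(2R,6S)-2-methyl-6-(4,4,5,5-tetramethyl-1,3,2-dioxaborolan-2-yl)heptyl]oxy}silane | C[C@H](CCC[C@H](C)B1OC(C)(C)C(C)(C)O1)CO[Si](C)(C)C(C)(C)C | intermediate
14 | (1R,4R)-4-(2,3-dimethoxyphenyl)-1-lithiopentyl 2,4,6-tri(propan-2-yl)benzoate (sparteine-bound) | CC(C)c1cc(C(C)C)c(C(=O)O[C@H]([Li])CC[C@@H](C)c2cccc(OC)c2OC)c(C(C)C)c1 | intermediate
15 | lithium boronate from 14 and 13 (boron bears pinacolate, the α-(TIB-oxy) carbon C1 and C11) | [Li+].CC(C)c1cc(C(C)C)c(C(=O)O[C@H]([B-]2(OC(C)(C)C(C)(C)O2)[C@@H](C)CCC[C@@H](C)CO[Si](C)(C)C(C)(C)C)CC[C@@H](C)c2cccc(OC)c2OC)c(C(C)C)c1 | intermediate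
16 | tert-butyl({(2R,6S,7S,10R)-10-(2,3-dimethoxyphenyl)-2,6-dimethyl-7-(4,4,5,5-tetramethyl-1,3,2-dioxaborolan-2-yl)undecyl}oxy)dimethylsilane | C[C@H](CCC[C@H](C)[C@@H](B1OC(C)(C)C(C)(C)O1)CC[C@@H](C)c1cccc(OC)c1OC)CO[Si](C)(C)C(C)(C)C | intermediate
17 | tert-butyl({(2R,6S,7S,10R)-10-(6-bromo-2,3-dimethoxyphenyl)-2,6-dimethyl-7-(4,4,5,5-tetramethyl-1,3,2-dioxaborolan-2-yl)undecyl}oxy)dimethylsilane | C[C@H](CCC[C@H](C)[C@@H](B1OC(C)(C)C(C)(C)O1)CC[C@@H](C)c1c(Br)ccc(OC)c1OC)CO[Si](C)(C)C(C)(C)C | intermediate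
18 | cyclic lithium borate: seven-membered ring B–C1–C2–C3–C4–C4a–C8a, boron also bearing pinacolate | [Li+].C[C@H](CCC[C@H](C)[C@@H]1CC[C@@H](C)c2c(ccc(OC)c2OC)[B-]13OC(C)(C)C(C)(C)O3)CO[Si](C)(C)C(C)(C)C | intermediate
19 | tert-butyl({(2R,6S)-6-[(1S,4R)-5,6-dimethoxy-4-methyl-1,2,3,4-tetrahydronaphthalen-1-yl]-2-methylheptyl}oxy)dimethylsilane | C[C@H](CCC[C@H](C)[C@@H]1CC[C@@H](C)c2c1ccc(OC)c2OC)CO[Si](C)(C)C(C)(C)C | intermediate
20 | 7-lithio derivative of 19 (Li ortho to the C6 methoxy group) | C[C@H](CCC[C@H](C)[C@@H]1CC[C@@H](C)c2c1cc([Li])c(OC)c2OC)CO[Si](C)(C)C(C)(C)C | intermediate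
21 | tert-butyl (5R,8S)-8-[(2S,6R)-7-{[tert-butyl(dimethyl)silyl]oxy}-6-methylheptan-2-yl]-3,4-dimethoxy-5-methyl-5,6,7,8-tetrahydronaphthalene-2-carboxylate | C[C@H](CCC[C@H](C)[C@@H]1CC[C@@H](C)c2c1cc(C(=O)OC(C)(C)C)c(OC)c2OC)CO[Si](C)(C)C(C)(C)C | intermediate
22 | tert-butyl (5R,8S)-8-[(2S,6R)-7-hydroxy-6-methylheptan-2-yl]-3,4-dimethoxy-5-methyl-5,6,7,8-tetrahydronaphthalene-2-carboxylate | C[C@H](CCC[C@H](C)[C@@H]1CC[C@@H](C)c2c1cc(C(=O)OC(C)(C)C)c(OC)c2OC)CO | intermediate
23 | 4-bromo-1,2-dimethoxybenzene | COc1ccc(Br)cc1OC | intermediate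
24 | acrylic acid (prop-2-enoic acid) | C=CC(=O)O | starting material
25 | (2E)-3-(3,4-dimethoxyphenyl)prop-2-enoic acid | COc1ccc(/C=C/C(=O)O)cc1OC | intermediate
26 | tert-butyl (5R,8S)-8-[(2S,6R)-7-{[(2E)-3-(3,4-dimethoxyphenyl)prop-2-enoyl]oxy}-6-methylheptan-2-yl]-3,4-dimethoxy-5-methyl-5,6,7,8-tetrahydronaphthalene-2-carboxylate | C[C@H](CCC[C@H](C)[C@@H]1CC[C@@H](C)c2c1cc(C(=O)OC(C)(C)C)c(OC)c2OC)COC(=O)/C=C/c1ccc(OC)c(OC)c1 | intermediate
27 | (5R,8S)-8-[(2S,6R)-7-{[(2E)-3-(3,4-dihydroxyphenyl)prop-2-enoyl]oxy}-6-methylheptan-2-yl]-3,4-dihydroxy-5-methyl-5,6,7,8-tetrahydronaphthalene-2-carboxylic acid | C[C@H](CCC[C@H](C)[C@@H]1CC[C@@H](C)c2c1cc(C(=O)O)c(O)c2O)COC(=O)/C=C/c1ccc(O)c(O)c1 | target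

**Totals**
Total steps: 16. Longest linear sequence: 10 (steps 2, 3, 4, 8, 9, 10, 11, 12, 15, 16; the side-chain branch 5, 6, 7, 8, 9, 10, 11, 12, 15, 16 is equally long).

**Three steps most likely to fail, with fallbacks**

Step 10 (the proposed ring contraction). Risks: t-BuLi may add to boron instead of exchanging bromine, the seven-membered borate may form slowly, and NBS may cause ipso-bromodeboronation or C7 bromination instead of the productive attack. The fallback uses known chemistry, sets out from 16 (step 9 is then skipped) and comes back at 19. The C–B bond of 16 is oxidised with retention (NaBO3·4H2O, THF/H2O) to (2R,5S,6S,10R)-11-{[tert-butyl(dimethyl)silyl]oxy}-2-(2,3-dimethoxyphenyl)-6,10-dimethylundecan-5-ol F1. Dess–Martin oxidation gives (2R,6S,10R)-11-{[tert-butyl(dimethyl)silyl]oxy}-2-(2,3-dimethoxyphenyl)-6,10-dimethylundecan-5-one F2. Mild Lewis-acid cyclodehydration (BF3·OEt2, CH2Cl2, 0 °C; Bradsher-type Friedel–Crafts closure para to the C6-OMe, kept mild to avoid epimerising C11) gives tert-butyl({(2R,6S)-6-[(4R)-5,6-dimethoxy-4-methyl-3,4-dihydronaphthalen-1-yl]-2-methylheptyl}oxy)dimethylsilane F3. Catalyst-controlled Ir–N,P (PHOX-type) asymmetric hydrogenation of the C1=C2 bond then sets C1 and delivers 19.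

Step 4 (aryl–boronate coupling with an ortho-methoxy aryllithium). Risks: the hindered borate may form slowly and NBS may brominate without triggering migration. The fallback sets out from 2 and comes back at 8. Aryllithium 6 is transmetalated (ZnCl2) and coupled with vinyl bromide (Pd(PPh3)4, Negishi) to 1-ethenyl-2,3-dimethoxybenzene F4. Ni-catalysed asymmetric hydrovinylation with ethylene (phosphoramidite ligand) gives 1-[(2R)-but-3-en-2-yl]-2,3-dimethoxybenzene F5. Linear-selective Rh/Xantphos hydroformylation gives (4R)-4-(2,3-dimethoxyphenyl)pentanal F6, and NaBH4 gives (4R)-4-(2,3-dimethoxyphenyl)pentan-1-ol F7. Mitsunobu esterification with 2,4,6-triisopropylbenzoic acid returns 8.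

Step 7 (Cu-catalysed Markovnikov hydroboration; the same reaction type is used in step 3). Risks: incomplete branched selectivity or ee on this substrate. The fallback sets out from 10 and comes back at 13, setting C11 by reagent control instead. Cu-catalysed coupling of 10 with vinylmagnesium bromide gives tert-butyl(dimethyl){[(2R)-2-methylpent-4-en-1-yl]oxy}silane F8. Ir-catalysed anti-Markovnikov hydroboration with HBpin gives tert-butyl(dimethyl){[(2R)-2-methyl-5-(4,4,5,5-tetramethyl-1,3,2-dioxaborolan-2-yl)pentyl]oxy}silane F9. Lithiation–borylation of F9 with ethyl 2,4,6-triisopropylbenzoate, s-BuLi and (+)-sparteine (same 1,2-metallate logic as step 8) gives 13.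

**Further compounds**
F1 | step 10 | (2R,5S,6S,10R)-11-{[tert-butyl(dimethyl)silyl]oxy}-2-(2,3-dimethoxyphenyl)-6,10-dimethylundecan-5-ol | C[C@H](CCC[C@H](C)[C@@H](O)CC[C@@H](C)c1cccc(OC)c1OC)CO[Si](C)(C)C(C)(C)C
F2 | step 10 | (2R,6S,10R)-11-{[tert-butyl(dimethyl)silyl]oxy}-2-(2,3-dimethoxyphenyl)-6,10-dimethylundecan-5-one | C[C@H](CCC[C@H](C)C(=O)CC[C@@H](C)c1cccc(OC)c1OC)CO[Si](C)(C)C(C)(C)C
F3 | step 10 | tert-butyl({(2R,6S)-6-[(4R)-5,6-dimethoxy-4-methyl-3,4-dihydronaphthalen-1-yl]-2-methylheptyl}oxy)dimethylsilane | C[C@H](CCC[C@H](C)C1=CC[C@@H](C)c2c1ccc(OC)c2OC)CO[Si](C)(C)C(C)(C)C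
F4 | step 4 | 1-ethenyl-2,3-dimethoxybenzene | C=Cc1cccc(OC)c1OC
F5 | step 4 | 1-[(2R)-but-3-en-2-yl]-2,3-dimethoxybenzene | C=C[C@@H](C)c1cccc(OC)c1OC
F6 | step 4 | (4R)-4-(2,3-dimethoxyphenyl)pentanal | O=CCC[C@@H](C)c1cccc(OC)c1OC
F7 | step 4 | (4R)-4-(2,3-dimethoxyphenyl)pentan-1-ol | OCCC[C@@H](C)c1cccc(OC)c1OC
F8 | step 7 | tert-butyl(dimethyl){[(2R)-2-methylpent-4-en-1-yl]oxy}silane | C[C@H](CC=C)CO[Si](C)(C)C(C)(C)C
F9 | step 7 | tert-butyl(dimethyl){[(2R)-2-methyl-5-(4,4,5,5-tetramethyl-1,3,2-dioxaborolan-2-yl)pentyl]oxy}silane | C[C@H](CCCB1OC(C)(C)C(C)(C)O1)CO[Si](C)(C)C(C)(C)C
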